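**Structural features**

The target is a flavonol: a benzene ring A fused through C4a–C8a to a 4-pyranone ring C, which carries the catechol ring B at C2 and a hydroxyl at C3. Ring A is hexasubstituted, with four contiguous oxygenated carbons C5–C8 and a fifth oxygen (O1) on C8a, so no C–H position is left for late functionalisation. Of the oxygens on C5–C8 only that on C5 is a free phenol, hydrogen-bonded to the C4 carbonyl; those on C6, C7 and C8 are methyl ethers, so the ring has to be differentiated as well as built. There is no stereocenter. The fragile groups are the catechol and the 3-hydroxy-4-pyranone enol (air oxidation in base), and ring A itself, which passes easily into a 5,8-quinone once O5 and O8 are both free. The real difficulty is ring A; the usual plans only move it into a pentaoxygenated acetophenone. The feature used here is that C5, C6, C7 and C8 with their four oxygens are the carbon–oxygen skeleton of squaric acid (C6 and C7 carry the methoxy groups of its dimethyl ester, C5 and C8 its carbonyl oxygens), while C4a=C8a is the C5=C6 double bond of a monocyclic 4-pyranone.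

**Logic of the disconnections**

13 to 12: the three O–CH2Ph bonds at O3, O3' and O4' are cut. The catechol and the enol stay masked through the organometallic and thermal steps and appear only at the end. The forward step must remove benzyl groups without touching the three methyl ethers or the C2=C3 bond.

12 to 11: the O8–CH3 bond is cut. In 11 the two free hydroxyls differ because O5–H is chelated to the C4 carbonyl and O8–H is not. The ring A precursor becomes a hydroquinone with a symmetrical 6,7-dimethoxy unit. The forward step must alkylate once, at O8.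

11 to 8 (key disconnection): the C5–C4a bond is cut and the C5–C8 bond of a four-membered ring is restored. Ring A disappears; C5–C8 become a cyclobutenone bound through its carbinol carbon (future C8) to C6 of a pyranone (future C8a). In one sentence, ring A is made last by thermal ring expansion of 8. A hexasubstituted arene is reduced to a monocyclic pyranone plus a four-carbon ring, and all six substituents of ring A are placed by the construction. The forward cascade must open the four-membered ring with the hydroxyl turning outward and close on C5 of the pyranone, in the absence of oxidants.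

8 to 5 and 6: the bond between the carbinol carbon and pyranone C6 is cut. 6 is symmetrical, so the addition raises no regiochemical question on the four-carbon unit, and the two halves are of similar size. The forward step needs a carbanion at C6 of 5 and 1,2-addition to a carbonyl of 6. An adduct through C5 of 5 would give the same 11 after ring expansion, so the constitution of ring A does not depend on the site of metalation.

5 to 3 and 4: the C2–C1' bond is cut. This joins ring B to ring C by a cross-coupling of a vinylogous acyl bromide. The forward step needs a base mild enough for the pyranone.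

3 to 2 to 1: the O3–CH2Ph bond and then the C2–Br bond are cut. The enolic hydroxyl of 1 directs the halogen to C2, the carbon that must carry ring B. The forward steps need monobromination and an etherification that spares the reactive C2–Br bond.

**Other disconnections considered**

Alternative 1: the first plan that comes to mind cuts O1–C2 and C3–O3 in ring C. Forward, a Claisen–Schmidt condensation of acetophenone A1 with aldehyde A2 gives chalcone A3, and Algar–Flynn–Oyamada oxidative cyclisation gives flavonol A4. Selective cleavage of the 5-methyl ether and hydrogenolysis would follow. Ring A is not addressed: A1 already holds all five oxygens and would have to be made by stepwise oxygenation of a simpler arene. The 6'-methoxy group of A3 twists the aryl ketone and is expected to divert the oxidative cyclisation toward an aurone. The 5-methyl ether of A4 must then be cleaved next to the 6-methyl ether. The chosen plan meets none of these selectivity problems, because the oxygen pattern comes from the symmetrical 6 and from chelation.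

Alternative 2: ring A by a Dötz benzannulation, cutting C5–C4a, C5–C6 and C7–C8. Forward, the chromium carbene complex A5 (from metalated 5) would combine with the dialkoxyalkyne A6 and one CO ligand to give A7, with 8-OMe and 5-OH set directly. The O-methylation needed to make A5 competes with O-alkylation of the pyranone carbonyl to a pyrylium salt. An electron-rich alkyne such as A6 is prone to multiple insertion and to cyclobutenone formation. The two tert-butyl ethers of A7 would then have to be exchanged for methyl ethers. That costs stoichiometric chromium and about three more steps, whereas 6 brings the 6,7-dimethoxy unit in its final form.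

Alternative 3: both bonds from ring C to ring A (O1–C8a and C4–C4a) made on an aryne. Forward, the symmetrical aryne A9, from silyl triflate A8, would take up the enolate oxygen of β-keto ester A10, and the aryl anion would then attack the ester to close the pyranone of A11. The symmetry of A9 removes the orientation question. However, β-dicarbonyl enolates are expected to attack arynes through carbon and give insertion into the C–C bond, not the chromone. A8 is itself a hexasubstituted benzene at least as long to make as A1, and A11 still needs the selective 5-demethylation. The difficulty is moved, not settled.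

Key step: step 5

Assumption: 1, 4 and 6 are bought; 8 and 10 each carry one stereocenter, are formed racemic and lose it on the way to the achiral target.

**Steps**

Step 1
Reactants: 1 3-hydroxy-4H-pyran-4-one (pyromeconic acid)
Product: 2 2-bromo-3-hydroxy-4H-pyran-4-one
Conditions: NBS (1.0 equiv), MeCN, 0 °C to rt
Reagents that add atoms: N-bromosuccinimide, O=C1CCC(=O)N1Br
Why: Electrophilic bromination of the enol of a 3-hydroxy-4-pyranone should occur at C2, the carbon ortho to the hydroxyl, as in the halogenation of kojic acid at the corresponding position; one equivalent at low temperature limits dibromination.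

Step 2
Reactants: 2 2-bromo-3-hydroxy-4H-pyran-4-one
Product: 3 3-(benzyloxy)-2-bromo-4H-pyran-4-one
Conditions: BnBr, K2CO3, DMF, rt
Reagents that add atoms: benzyl bromide, BrCc1ccccc1
Why: Williamson etherification of the acidic enolic hydroxyl; the non-nucleophilic medium spares the C2–Br bond, which is a vinylogous acyl bromide.

Step 3
Reactants: 3 3-(benzyloxy)-2-bromo-4H-pyran-4-one; 4 [3,4-bis(benzyloxy)phenyl]boronic acid
Product: 5 3-(benzyloxy)-2-[3,4-bis(benzyloxy)phenyl]-4H-pyran-4-one
Conditions: Pd(PPh3)4 (5 mol %), Na2CO3 (2 M aq), DME, 85 °C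
Reagents that add atoms: none
Why: Suzuki–Miyaura coupling; the C2–Br bond of a 4-pyranone should add readily to zerovalent palladium, as 2-halochromones do, and the carbonate base is mild enough for the pyranone ring.

Step 4
Reactants: 5 3-(benzyloxy)-2-[3,4-bis(benzyloxy)phenyl]-4H-pyran-4-one; 6 dimethyl squarate (3,4-dimethoxycyclobut-3-ene-1,2-dione)
Product: 8 4-{5-(benzyloxy)-6-[3,4-bis(benzyloxy)phenyl]-4-oxo-4H-pyran-2-yl}-4-hydroxy-2,3-dimethoxycyclobut-2-en-1-one (racemic), via C6-magnesiated pyranone 7 (not isolated)
Conditions: TMPMgCl·LiCl (1.1 equiv), THF, −40 °C; then 6, −78 to −40 °C; sat. NH4Cl (aq), −40 °C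
Reagents that add atoms: none
Why: Deprotonative magnesiation of a 4-pyranone at the sp2 C–H next to the ring oxygen (C6, the only such position left in 5 and more acidic than C5–H), as in the metalation of chromones with TMP bases, then 1,2-addition of the organomagnesium to one of the two equivalent carbonyls of 6; the carbinol stereocenter forms racemic and is lost in step 5, and the cold neutral quench keeps 8 from rearranging to a cyclobutenedione.

Step 5
Reactants: 8 4-{5-(benzyloxy)-6-[3,4-bis(benzyloxy)phenyl]-4-oxo-4H-pyran-2-yl}-4-hydroxy-2,3-dimethoxycyclobut-2-en-1-one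
Product: 11 3-(benzyloxy)-2-[3,4-bis(benzyloxy)phenyl]-5,8-dihydroxy-6,7-dimethoxy-4H-chromen-4-one, via dienylketene 9 (not isolated), via cyclohexadienone 10 (not isolated)
Conditions: PhMe (degassed), 110 °C, Ar
Reagents that add atoms: none
Why: This is a Moore rearrangement, the thermal ring expansion of a squarate-derived 4-hydroxycyclobutenone with an unsaturated 4-substituent (closest known cases: 4-aryl, 4-heteroaryl and 4-alkenyl adducts giving hydroquinones). Conrotatory 4π ring opening of 8 should give dienylketene 9, with the hydroxyl donor rotating outward so that the pyranonyl group turns inward and ends cis to the ketene. A thermal disrotatory 6π electrocyclisation then joins the ketene carbon to C5 of the pyranone (the future C5–C4a bond) and closes the only new ring, the six-membered carbocycle of 10. The C4a–H of 10 lies between two carbonyl groups, so enolisation to the aromatic hydroquinone 11 should be fast and irreversible; the transient C4a stereocenter and that of 8 are lost, and no stereocontrol is needed. The selectivity needed is closure at C5 and not capture of the ketene by the hydroxyl or by O1: outward rotation puts the hydroxyl trans to the ketene, attack by O1 would only give an unproductive oxonium, and C5 is the nucleophilic carbon of the 4-pyranone (β-carbon of the O1–C6=C5 enol ether), matched to the electrophilic ketene carbon. The placing of 5-OH, 6-OMe, 7-OMe and 8-OH follows from the atom sequence of the squarate unit without any regiochemical choice. Air is excluded because 11 would otherwise be oxidised to the 5,8-quinone.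

Step 6
Reactants: 11 3-(benzyloxy)-2-[3,4-bis(benzyloxy)phenyl]-5,8-dihydroxy-6,7-dimethoxy-4H-chromen-4-one
Product: 12 3-(benzyloxy)-2-[3,4-bis(benzyloxy)phenyl]-5-hydroxy-6,7,8-trimethoxy-4H-chromen-4-one
Conditions: MeI (1.1 equiv), K2CO3 (1.2 equiv), DMF (degassed), 0 °C to rt, Ar
Reagents that add atoms: iodomethane, CI
Why: Chelation-controlled partial O-methylation, classical for 5,8-dihydroxyflavones: O5–H is hydrogen-bonded to the C4 carbonyl and is the less acidic and less nucleophilic, so one equivalent of MeI should alkylate the 8-phenoxide only.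

Step 7
Reactants: 12 3-(benzyloxy)-2-[3,4-bis(benzyloxy)phenyl]-5-hydroxy-6,7,8-trimethoxy-4H-chromen-4-one
Product: 13 2-(3,4-dihydroxyphenyl)-3,5-dihydroxy-6,7,8-trimethoxy-4H-chromen-4-one (3,5,3',4'-tetrahydroxy-6,7,8-trimethoxyflavone)
Conditions: H2 (1 atm), 10% Pd/C, EtOAc–MeOH, rt
Reagents that add atoms: none
Why: Hydrogenolysis of the three benzyl ethers over palladium on carbon; aryl methyl ethers and the C2=C3 bond of the flavone are not expected to react at atmospheric pressure.

**Compound list**

1 | 3-hydroxy-4H-pyran-4-one (pyromeconic acid) | O=c1ccocc1O | starting material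
2 | 2-bromo-3-hydroxy-4H-pyran-4-one | O=c1ccoc(Br)c1O | intermediate
3 | 3-(benzyloxy)-2-bromo-4H-pyran-4-one | O=c1ccoc(Br)c1OCc1ccccc1 | intermediate
4 | [3,4-bis(benzyloxy)phenyl]boronic acid | OB(O)c1ccc(OCc2ccccc2)c(OCc2ccccc2)c1 | starting material
5 | 3-(benzyloxy)-2-[3,4-bis(benzyloxy)phenyl]-4H-pyran-4-one | O=c1ccoc(-c2ccc(OCc3ccccc3)c(OCc3ccccc3)c2)c1OCc1ccccc1 | intermediate
6 | dimethyl squarate (3,4-dimethoxycyclobut-3-ene-1,2-dione) | COC1=C(OC)C(=O)C1=O | starting material
7 | {5-(benzyloxy)-6-[3,4-bis(benzyloxy)phenyl]-4-oxo-4H-pyran-2-yl}magnesium chloride, LiCl complex | O=c1cc([Mg]Cl)oc(-c2ccc(OCc3ccccc3)c(OCc3ccccc3)c2)c1OCc1ccccc1.[Li+].[Cl-] | intermediate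
8 | 4-{5-(benzyloxy)-6-[3,4-bis(benzyloxy)phenyl]-4-oxo-4H-pyran-2-yl}-4-hydroxy-2,3-dimethoxycyclobut-2-en-1-one (racemic) | COC1=C(OC)C(O)(c2cc(=O)c(OCc3ccccc3)c(-c3ccc(OCc4ccccc4)c(OCc4ccccc4)c3)o2)C1=O | intermediate
9 | (3Z)-4-{5-(benzyloxy)-6-[3,4-bis(benzyloxy)phenyl]-4-oxo-4H-pyran-2-yl}-4-hydroxy-2,3-dimethoxybuta-1,3-dien-1-one (dienylketene) | COC(=C=O)/C(OC)=C(/O)c1cc(=O)c(OCc2ccccc2)c(-c2ccc(OCc3ccccc3)c(OCc3ccccc3)c2)o1 | intermediate
10 | 3-(benzyloxy)-2-[3,4-bis(benzyloxy)phenyl]-8-hydroxy-6,7-dimethoxy-4aH-chromene-4,5-dione (racemic at C4a) | COC1=C(OC)C(O)=C2OC(-c3ccc(OCc4ccccc4)c(OCc4ccccc4)c3)=C(OCc3ccccc3)C(=O)C2C1=O | intermediate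
11 | 3-(benzyloxy)-2-[3,4-bis(benzyloxy)phenyl]-5,8-dihydroxy-6,7-dimethoxy-4H-chromen-4-one | COc1c(OC)c(O)c2c(=O)c(OCc3ccccc3)c(-c3ccc(OCc4ccccc4)c(OCc4ccccc4)c3)oc2c1O | intermediate
12 | 3-(benzyloxy)-2-[3,4-bis(benzyloxy)phenyl]-5-hydroxy-6,7,8-trimethoxy-4H-chromen-4-one | COc1c(OC)c(O)c2c(=O)c(OCc3ccccc3)c(-c3ccc(OCc4ccccc4)c(OCc4ccccc4)c3)oc2c1OC | intermediate
13 | 2-(3,4-dihydroxyphenyl)-3,5-dihydroxy-6,7,8-trimethoxy-4H-chromen-4-one | COc1c(OC)c(O)c2c(=O)c(O)c(-c3ccc(O)c(O)c3)oc2c1OC | target

**Step count and risks**

Total steps: 7. Longest linear sequence: 7 steps (from 1); 4 and 6 enter as purchased partners.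

Step 5 (key step). The most likely failure is capture of the ketene by the tertiary hydroxyl, giving a butenolide. This could happen if the electron-poor pyranonyl group weakens the preference for outward rotation of the hydroxyl, or if closure on C5 is slower than for the usual aryl groups. A second possibility is oxidation of the hydroquinone during isolation. Fallback, from 8 and back to the route at 12: the tertiary hydroxyl is methylated first (MeI, Ag2O, MeCN, rt) to give 4-{5-(benzyloxy)-6-[3,4-bis(benzyloxy)phenyl]-4-oxo-4H-pyran-2-yl}-2,3,4-trimethoxycyclobut-2-en-1-one F1. Thermolysis of F1 in toluene at 110 °C should give 12 directly, because the ether oxygen becomes O8 and the ketene oxygen becomes the 5-hydroxyl. No free hydroxyl is present to trap the ketene, no hydroquinone is formed, and step 6 is no longer needed.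

Step 4. The most likely failures are carbonyl-directed deprotonation at C5 in place of C6, and addition of the organomagnesium to the C4 carbonyl of a second molecule of 5. An adduct through C5 would still converge on 11, but a mixture would complicate isolation. Fallback, from 5 and back to the route at 11: the metal is placed by halogen–magnesium exchange at the other carbon. Iodination α to the carbonyl, the usual site of electrophilic halogenation of 4-pyranones and chromones (N-iodosuccinimide, CF3CO2H cat., MeCN), should give 3-(benzyloxy)-2-[3,4-bis(benzyloxy)phenyl]-5-iodo-4H-pyran-4-one F2. Exchange with iPrMgCl·LiCl in THF at −40 °C gives {5-(benzyloxy)-6-[3,4-bis(benzyloxy)phenyl]-4-oxo-4H-pyran-3-yl}magnesium chloride F3, which is added to 6 at −78 °C to give 4-{5-(benzyloxy)-6-[3,4-bis(benzyloxy)phenyl]-4-oxo-4H-pyran-3-yl}-4-hydroxy-2,3-dimethoxycyclobut-2-en-1-one F4. Thermolysis of F4 as in step 5 closes the ketene carbon on C6 of the pyranone and should give the same hydroquinone 11, with the carbinol carbon now becoming C5.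

Step 6. The most likely failures are further alkylation at the chelated O5 when the reagent is in local excess, and oxidation of the electron-rich phenoxide to the 5,8-quinone by traces of oxygen in base. Fallback, from 11 and back to the route at 13: exhaustive methylation (excess Me2SO4, K2CO3, acetone, reflux) gives 3-(benzyloxy)-2-[3,4-bis(benzyloxy)phenyl]-5,6,7,8-tetramethoxy-4H-chromen-4-one F5 (the same structure as A11). BCl3 in CH2Cl2 at −78 to 0 °C should then cleave the 5-methyl ether by chelation to the C4 carbonyl, and the three benzyl ethers, giving 13 without step 7.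

**Further compounds**

F1 | step 5 | 4-{5-(benzyloxy)-6-[3,4-bis(benzyloxy)phenyl]-4-oxo-4H-pyran-2-yl}-2,3,4-trimethoxycyclobut-2-en-1-one (racemic) | COC1=C(OC)C(OC)(c2cc(=O)c(OCc3ccccc3)c(-c3ccc(OCc4ccccc4)c(OCc4ccccc4)c3)o2)C1=O
F2 | step 4 | 3-(benzyloxy)-2-[3,4-bis(benzyloxy)phenyl]-5-iodo-4H-pyran-4-one | O=c1c(I)coc(-c2ccc(OCc3ccccc3)c(OCc3ccccc3)c2)c1OCc1ccccc1
F3 | step 4 | {5-(benzyloxy)-6-[3,4-bis(benzyloxy)phenyl]-4-oxo-4H-pyran-3-yl}magnesium chloride | O=c1c([Mg]Cl)coc(-c2ccc(OCc3ccccc3)c(OCc3ccccc3)c2)c1OCc1ccccc1
F4 | step 4 | 4-{5-(benzyloxy)-6-[3,4-bis(benzyloxy)phenyl]-4-oxo-4H-pyran-3-yl}-4-hydroxy-2,3-dimethoxycyclobut-2-en-1-one (racemic) | COC1=C(OC)C(O)(c2coc(-c3ccc(OCc4ccccc4)c(OCc4ccccc4)c3)c(OCc3ccccc3)c2=O)C1=O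
F5 | step 6 | 3-(benzyloxy)-2-[3,4-bis(benzyloxy)phenyl]-5,6,7,8-tetramethoxy-4H-chromen-4-one | COc1c(OC)c(OC)c2c(=O)c(OCc3ccccc3)c(-c3ccc(OCc4ccccc4)c(OCc4ccccc4)c3)oc2c1OC
A1 | alternative 1 | 1-(2-hydroxy-3,4,5,6-tetramethoxyphenyl)ethan-1-one | CC(=O)c1c(O)c(OC)c(OC)c(OC)c1OC
A2 | alternative 1 | 3,4-bis(benzyloxy)benzaldehyde | O=Cc1ccc(OCc2ccccc2)c(OCc2ccccc2)c1
A3 | alternative 1 | (E)-3-[3,4-bis(benzyloxy)phenyl]-1-(2-hydroxy-3,4,5,6-tetramethoxyphenyl)prop-2-en-1-one | COc1c(OC)c(OC)c(C(=O)/C=C/c2ccc(OCc3ccccc3)c(OCc3ccccc3)c2)c(O)c1OC
A4 | alternative 1 | 2-[3,4-bis(benzyloxy)phenyl]-3-hydroxy-5,6,7,8-tetramethoxy-4H-chromen-4-one | COc1c(OC)c(OC)c2c(=O)c(O)c(-c3ccc(OCc4ccccc4)c(OCc4ccccc4)c3)oc2c1OC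
A5 | alternative 2 | pentacarbonyl{[5-(benzyloxy)-6-[3,4-bis(benzyloxy)phenyl]-4-oxo-4H-pyran-2-yl](methoxy)methylidene}chromium | COC(c1cc(=O)c(OCc2ccccc2)c(-c2ccc(OCc3ccccc3)c(OCc3ccccc3)c2)o1)=[Cr](=C=O)(=C=O)(=C=O)(=C=O)=C=O
A6 | alternative 2 | di-tert-butoxyethyne | CC(C)(C)OC#COC(C)(C)C
A7 | alternative 2 | 3-(benzyloxy)-2-[3,4-bis(benzyloxy)phenyl]-6,7-di-tert-butoxy-5-hydroxy-8-methoxy-4H-chromen-4-one | COc1c(OC(C)(C)C)c(OC(C)(C)C)c(O)c2c(=O)c(OCc3ccccc3)c(-c3ccc(OCc4ccccc4)c(OCc4ccccc4)c3)oc12
A8 | alternative 3 | 2,3,4,5-tetramethoxy-6-(trimethylsilyl)phenyl trifluoromethanesulfonate | COc1c(OC)c(OC)c([Si](C)(C)C)c(OS(=O)(=O)C(F)(F)F)c1OC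
A9 | alternative 3 | 3,4,5,6-tetramethoxybenzyne (1,2-didehydro-3,4,5,6-tetramethoxybenzene) | COC1=C(OC)C(OC)=C(OC)C#C1
A10 | alternative 3 | methyl 2-(benzyloxy)-3-[3,4-bis(benzyloxy)phenyl]-3-oxopropanoate (racemic) | COC(=O)C(OCc1ccccc1)C(=O)c1ccc(OCc2ccccc2)c(OCc2ccccc2)c1
A11 | alternative 3 | 3-(benzyloxy)-2-[3,4-bis(benzyloxy)phenyl]-5,6,7,8-tetramethoxy-4H-chromen-4-one | COc1c(OC)c(OC)c2c(=O)c(OCc3ccccc3)c(-c3ccc(OCc4ccccc4)c(OCc4ccccc4)c3)oc2c1OC
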